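Assumption: the target has no stereocentre and is drawn without an axial descriptor, so the hindered C6–C8'' axis is left unspecified; all biaryls are planned as racemates and 18 as a mixture of diastereomers.

## Structural features

The target is a biflavone of two identical 5,7-dihydroxy-2-(4-methoxyphenyl)chromen-4-one units, each with rings A (benzo), C (pyranone) and B (4-methoxyphenyl). A single bond joins C6 of unit 1 to C8 of unit 2, so the two rings A form a biaryl. The only stereochemical element is this biaryl axis, which carries four ortho substituents (5-OH and 7-OH of unit 1, 7-OH and C8a–O1 of unit 2). Fragile features are the four free phenols on two phloroglucinol rings (oxidation, C-alkylation), the two chromone enones (conjugate addition, ring opening by alkoxide, reduction) and the two aryl methyl ethers, which must outlast whatever unmasks the phenols. The difficulty is twofold. The biaryl bond lies between two carbons that each sit between two oxygens, the worst case for a cross-coupling. The two rings A are also annulated differently: in unit 1 the biaryl carbon is para to the ring carbon bearing O1, in unit 2 it is ortho, and an unselective late acylation would blur this. The key step exploits the fact that ring A of unit 2 is a 2-arylphloroglucinol. C4a, C5, C6 and C7 come from a cyclobutenone and C8 and C8a from an aryl alkyne, so the ring is built around the aryl group and the biaryl bond is never made by coupling. The oxygens at C7, C8a and C5 arrive as free phenol, silyl ether and benzyl ether.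

## Logic of the disconnections

21 to 20. The four O–CH2Ph bonds at O5 and O7 of both units are cut. Benzyl is the one group that leaves under conditions inert to the two O–CH3 bonds. The gain is that every earlier step handles a non-acidic, oxidation-resistant compound. The forward hydrogenolysis must spare the two C2=C3 enones.

20 to 19. The O1–C2 bonds of both pyranones are cut. Each ring C is the oxa-Michael adduct of a phenol to an aryl ynone, so both rings can close in one operation. The forward step must close 6-endo and not 5-exo. 19 has exactly one free hydroxyl beside each ynone, para to the biaryl carbon in unit 1 and ortho to it in unit 2, which fixes the 6- and 8-linkages.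

19 to 18 to 16 and 17. The C3–C4 bonds of both units are cut, after taking C4 down to the alcohol level. All of ring B, C2 and C3 then sit in commercial 17, and 16 is a bis(salicylaldehyde). The forward addition must succeed twice on aldehydes that are di-ortho-substituted and carry an ortho-phenoxide, and the oxidation must leave the phenols alone.

16 to 15. The C4a–C4 bonds of both units are cut. A Friedel–Crafts or Fries acetylation is avoided for two reasons. Lewis acids endanger four benzyl ethers on phloroglucinol rings. In unit 2, C6 is para to the freed phenol and as activated as C4a, so one free ortho carbon alone does not secure the 8-linkage. A formyl group placed through the magnesium phenoxide goes only ortho, under basic conditions. The gain is a biaryl, 15, that carries oxygen substituents only. The demand is one free hydroxyl per ring, at C8a of each unit.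

15 to 13 to 12. The O–benzyl bond at C7 of unit 2 is cut, together with the O–Si bond at C8a of unit 2 and the O–CH2OCH3 bond at C8a of unit 1. In 12 the three oxygens of ring A of unit 2 are in three different states. Capping the single phenol and then releasing the silyl and acetal oxygens gives the pattern "benzyl for every future hydroxyl, free hydroxyl for every future O1". Both units can then be annulated in parallel, not one after the other. The silyl ether must survive the benzylation and the acid must spare the benzyl ethers.

12 to 5 and 7. The bonds C7–C8, C8a–C4a and C6–C7 of unit 2 are cut. Ring A of unit 2 is removed around the biaryl carbon, so the tetra-ortho-substituted bond is carried in as the aryl–alkyne bond of 5. The gain is one arene with a two-carbon chain and a four-carbon ring. The forward step needs a single regiochemistry in the ketene–alkyne union and must tolerate a di-ortho-substituted aryl on the reacting alkyne carbon.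

5 to 3 to 2 to 1. The alkyne is traced to the ester carbonyl plus a one-carbon carbenoid, the aryl–C8 bond arising by a 1,2-aryl shift. Two O–benzyl bonds and one O–CH2OCH3 bond are also cut. The ester carbon of 1 marks the future biaryl position between two equivalent oxygens (later O5 and O7 of unit 1) and para to the third (later O1 of unit 1). That third hydroxyl is the only one not hydrogen-bonded to the ester and can be alkylated first. The demand is a homologation of a hindered ester that does not attack the benzyl ethers.

7 to 6. The enol-ether C3–O bond is exchanged. The oxygen at C5 of unit 2 must end as a hydroxyl, so the ethyl group of commercial 6 is replaced by benzyl and all four phenols are released by one hydrogenolysis. The exchange must run below the temperature at which the four-membered ring opens.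

## Other disconnections considered

Alternative 1: The cut is the C2=C3 bond of both pyranones. In the forward step the bis(acylmethylenephosphorane) bis(4-methoxybenzoate) A2 would be heated in toluene. Each ylide carbon would attack the ester carbonyl on the neighbouring phenol oxygen, and both rings C would close to A1, which is the same compound as 20.
- In its favour: the conditions are neutral, both pyranones form at once, and no other ring size can form.
- Against it here: it is a ring-C closure only and leaves the hindered biaryl bond and the different orientation of the two rings A unsolved. A2 also needs a carboxyl-level carbon at C4a of each ring A. That means oxidising 16 or carboxylating 15, then activation, ylide acylation of two di-ortho-substituted benzoyl groups and aroylation. Ester carbonyls are also sluggish Wittig acceptors.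
- Comparison: as a path from 15 to 20 it equals steps 8–11 in step count and is better in the security of the closure. It is worse in atom economy and in access to its precursor. It presupposes a biaryl such as 15, so it could serve as an endgame for the chosen ring-A construction but not replace it.

Alternative 2: The cut is the bond in ring A of unit 1 from C6, the carbon bearing unit 2, to a neighbouring oxygenated carbon. In the forward step the methyl 3,5-dioxohexanoate A4, attached through its C6 methylene to C8 of a finished unit-2 flavone, would be treated with Mg(OMe)2 in methanol. The benzylic carbanion would attack the ester carbonyl and the triketone would enolise to the phloroglucinol A3.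
- In its favour: the hindered bond starts as a benzylic C–C bond, so the steric problem is avoided as well as in the chosen plan. The reagents are cheap and robust, and the 8-attachment is fixed by the side chain on a ready-made flavone.
- Against it here: A3 has three free hydroxyls on a locally symmetrical ring. The later pyranone could close on the oxygen para to the biaryl bond (6-linked, wanted) or on an ortho oxygen (8-linked isomer), and nothing in A3 decides between them. The polycarbonyl chain can also close by aldol or O-acylation, and methoxide is in contact with the chromone of unit 2. The two flavones are made one after the other.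
- Comparison: structurally both plans grow a ring A around the biaryl carbon. The alternative is equal on the steric issue and better on robustness and scale. Mechanistically it is ionic with several competing modes, whereas the pericyclic cascade has one dictated regiochemistry. It is worse on oxygen differentiation and on step economy.

Alternative 3: The cut is C8–C8a and C4a–C5 of unit 2. In the forward step the 4-aryl-1-methoxy-1,3-bis(trimethylsilyloxy)buta-1,3-diene A6 would add across C5=C6 of the bromopyranone A7, diene C4 to the oxygen-bearing carbon and diene C1 to the brominated carbon. Loss of HBr and methanol would aromatise ring A to A5.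
- In its favour: the pyranone and ring B of unit 2 exist before ring A, so unit 2 needs no later chromone construction and its 5- and 7-hydroxyls appear free. On unit 2 this is more convergent than the chosen plan. The biaryl bond again comes in on an open-chain carbon, and the regiochemistry is set by the polarity of an oxygenated π system.
- Against it here: the bond-forming diene terminus carries the 2,4,6-trioxygenated aryl and must attack a pyranone, a weak acceptor. The s-cis diene with that aryl is strained. In A5 all three oxygens of the pendant ring are benzyl ethers, so the para oxygen that must become O1 of unit 1 cannot be freed selectively without a redesign. The free 5,7-diol must also be capped again. A6 needs the same arylacetic homologation that leads to 5, so nothing is saved before the key step.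
- Comparison: it equals the chosen plan in rings formed and in the principle of regiocontrol, and is better in convergence for unit 2. It is worse in the expected reactivity of the hindered terminus and in the differentiation of unit 1. The overall step count would be similar.

Key step: step 5

## Route

Step 1
Reactants: 1 methyl 2,4,6-trihydroxybenzoate
Product: 2 methyl 2,6-dihydroxy-4-(methoxymethoxy)benzoate
Conditions: MeOCH2Cl (1.05 equiv), i-Pr2NEt, CH2Cl2, 0 °C
Reagents that add atoms: chloromethyl methyl ether, COCCl
Why: O-alkylation (Williamson type) of the 4-hydroxyl, the most acidic and the only one not hydrogen-bonded to the ester; limiting the chloride should keep the two chelated hydroxyls free.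

Step 2
Reactants: 2 methyl 2,6-dihydroxy-4-(methoxymethoxy)benzoate
Product: 3 methyl 2,6-bis(benzyloxy)-4-(methoxymethoxy)benzoate
Conditions: BnBr, K2CO3, DMF, 60 °C
Reagents that add atoms: benzyl bromide, BrCc1ccccc1
Why: Williamson etherification of both chelated phenols under forcing but non-acidic conditions; the acetal and the ester are inert to carbonate.

Step 3
Reactants: 3 methyl 2,6-bis(benzyloxy)-4-(methoxymethoxy)benzoate
Product: 5 {[2,6-bis(benzyloxy)-4-(methoxymethoxy)phenyl]ethynyloxy}tri(propan-2-yl)silane, via lithium ynolate 4 (not isolated)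
Conditions: CH2Br2, lithium 2,2,6,6-tetramethylpiperidide (2.2 equiv), THF, −78 °C; n-BuLi, −78 to 0 °C; TIPSOTf, −78 °C to rt
Reagents that add atoms: dibromomethane, BrCBr; triisopropylsilyl trifluoromethanesulfonate, CC(C)[Si](OS(=O)(=O)C(F)(F)F)(C(C)C)C(C)C
Why: Kowalski ester homologation: LiCHBr2 adds to the ester, and enolisation, bromine–lithium exchange and a 1,2-shift of the electron-rich aryl give ynolate 4. The bulky silyl triflate should silylate 4 on oxygen. Butyllithium is kept near one equivalent and at or below 0 °C to spare the benzyl ethers.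

Step 4
Reactants: 6 3-ethoxycyclobut-2-en-1-one
Product: 7 3-(benzyloxy)cyclobut-2-en-1-one
Conditions: BnOH (4 equiv), TsOH·H2O (2 mol%), neat, 30 °C, 20 mbar
Reagents that add atoms: benzyl alcohol, OCc1ccccc1
Why: Acid-catalysed transetherification of a vinylogous ester by addition–elimination at C3, the same mode by which this ring exchanges its alkoxy group for amines. Removal of ethanol under reduced pressure drives it, and the temperature stays far below that of ring opening.

Step 5
Reactants: 7 3-(benzyloxy)cyclobut-2-en-1-one; 5 {[2,6-bis(benzyloxy)-4-(methoxymethoxy)phenyl]ethynyloxy}tri(propan-2-yl)silane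
Product: 12 2',4,6'-tris(benzyloxy)-4'-(methoxymethoxy)-6-(triisopropylsilyloxy)-[1,1'-biphenyl]-2-ol, via vinylketene 8 (not isolated), via cyclobutenone adduct 9 (not isolated), via dienylketene 10 (not isolated), via cyclohexadienone 11 (not isolated)
Conditions: 7 (1.3 equiv), toluene (0.3 M), 80 °C then 110 °C, argon
Reagents that add atoms: none
Why: Danheiser benzannulation of a cyclobutenone with a silyl ynol ether. At 80 °C 7 opens in a 4π electrocyclic step to vinylketene 8; the alkyne carbon of 5 remote from oxygen, the nucleophilic terminus of the ynol ether, bonds to the ketene carbonyl carbon and the oxygen-bearing carbon to the ketene α-carbon, which gives 9 and forms C7–C8 and C8a–C4a of unit 2. A second 4π opening gives dienylketene 10, whose ketene carbon and terminal methylene close ring A by a thermal disrotatory 6π electrocyclisation (C6–C7) to 11, and enolisation gives phenol 12. No stereocentre survives: the sp3 carbon of 9 is lost on ring opening, the alkene geometry of 10 corrects itself through reversible opening, and the axis of 12 is not stereogenic because the pendant aryl is symmetrically substituted. The regiochemistry that is needed, aryl between the free hydroxyl and the silyl ether with benzyloxy para to it, follows from the polarisation of the ynol ether and from the benzyloxy group on C3 of 7. The chemoselectivity that is needed, capture of 8 by the alkyne ahead of ketene dimerisation or acylation of 12, is helped by the high nucleophilicity of the ynol ether, a small excess of 7 and moderate concentration. Hydroxyl and silyloxy groups are meta, which rules out silyl migration, and the benzyl, acetal and silyl ethers are inert under neutral thermal conditions.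

Step 6
Reactants: 12 2',4,6'-tris(benzyloxy)-4'-(methoxymethoxy)-6-(triisopropylsilyloxy)-[1,1'-biphenyl]-2-ol
Product: 13 triisopropyl{[2',4,6,6'-tetrakis(benzyloxy)-4'-(methoxymethoxy)-[1,1'-biphenyl]-2-yl]oxy}silane
Conditions: BnBr, K2CO3, DMF, 25 °C
Reagents that add atoms: benzyl bromide, BrCc1ccccc1
Why: Williamson etherification of the only free phenol, the future 7-OH of unit 2; the hindered triisopropylsilyl aryl ether should survive anhydrous carbonate at room temperature.

Step 7
Reactants: 13 triisopropyl{[2',4,6,6'-tetrakis(benzyloxy)-4'-(methoxymethoxy)-[1,1'-biphenyl]-2-yl]oxy}silane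
Product: 15 2',4,6,6'-tetrakis(benzyloxy)-[1,1'-biphenyl]-2,4'-diol, via desilylated phenol 14 (not isolated)
Conditions: Bu4NF, THF, 0 °C; then conc. HCl, MeOH, 50 °C
Reagents that add atoms: none
Why: Fluoride cleaves the aryl silyl ether to 14, and acid-catalysed acetal exchange with methanol removes the methoxymethyl group; benzyl aryl ethers tolerate both. The two oxygens now free are those that become O1 of unit 2 and O1 of unit 1.

Step 8
Reactants: 15 2',4,6,6'-tetrakis(benzyloxy)-[1,1'-biphenyl]-2,4'-diol
Product: 16 2',4,6,6'-tetrakis(benzyloxy)-2,4'-dihydroxy-[1,1'-biphenyl]-3,3'-dicarbaldehyde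
Conditions: MgCl2 (anhydrous), Et3N, (CH2O)n, THF, 65 °C; then 1 M HCl
Reagents that add atoms: paraformaldehyde, as formaldehyde, C=O
Why: Casiraghi–Skattebøl magnesium-mediated ortho-formylation: the C–C bond forms inside the magnesium phenoxide–formaldehyde complex and a second formaldehyde accepts hydride, so only a carbon ortho to a phenol can react. In unit 2 this is C4a and not the para carbon C6; in unit 1 the two ortho carbons are equivalent; no acid touches the benzyl ethers.

Step 9
Reactants: 16 2',4,6,6'-tetrakis(benzyloxy)-2,4'-dihydroxy-[1,1'-biphenyl]-3,3'-dicarbaldehyde; 17 1-ethynyl-4-methoxybenzene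
Product: 18 1,1'-[2',4,6,6'-tetrakis(benzyloxy)-2,4'-dihydroxy-[1,1'-biphenyl]-3,3'-diyl]bis[3-(4-methoxyphenyl)prop-2-yn-1-ol]
Conditions: 17 (6 equiv), n-BuLi, THF, −78 °C; then 16, −78 °C to rt; aq. NH4Cl
Reagents that add atoms: none
Why: 1,2-Addition of a lithium acetylide to an aldehyde; the excess covers deprotonation of the two phenols, and lithium chelation between phenoxide and formyl oxygen should keep the aldehydes reactive. The two carbinol centres form without control and are removed in step 10; 18 is carried on crude because the electron-rich benzylic alcohols ionise easily.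

Step 10
Reactants: 18 1,1'-[2',4,6,6'-tetrakis(benzyloxy)-2,4'-dihydroxy-[1,1'-biphenyl]-3,3'-diyl]bis[3-(4-methoxyphenyl)prop-2-yn-1-ol]
Product: 19 1,1'-[2',4,6,6'-tetrakis(benzyloxy)-2,4'-dihydroxy-[1,1'-biphenyl]-3,3'-diyl]bis[3-(4-methoxyphenyl)prop-2-yn-1-one]
Conditions: MnO2 (activated, excess), CH2Cl2, rt
Reagents that add atoms: none
Why: MnO2 oxidation of alcohols that are both benzylic and propargylic; the phenols, hydrogen-bonded to the new carbonyls, and the benzyl ethers are not affected.

Step 11
Reactants: 19 1,1'-[2',4,6,6'-tetrakis(benzyloxy)-2,4'-dihydroxy-[1,1'-biphenyl]-3,3'-diyl]bis[3-(4-methoxyphenyl)prop-2-yn-1-one]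
Product: 20 5,7-bis(benzyloxy)-6-[5,7-bis(benzyloxy)-2-(4-methoxyphenyl)-4-oxo-4H-chromen-8-yl]-2-(4-methoxyphenyl)-4H-chromen-4-one
Conditions: DMAP (20 mol%), DMF, 40 °C
Reagents that add atoms: none
Why: Nucleophile-catalysed 6-endo-dig oxa-Michael cyclisation of ortho-hydroxyaryl ynones to flavones: DMAP adds to the β-carbon and the phenoxide displaces it by addition–elimination, which directs closure to the six-membered ring. The only hydroxyl beside each ynone is the one at C8a, so unit 1 closes para and unit 2 ortho to the biaryl carbon.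

Step 12
Reactants: 20 5,7-bis(benzyloxy)-6-[5,7-bis(benzyloxy)-2-(4-methoxyphenyl)-4-oxo-4H-chromen-8-yl]-2-(4-methoxyphenyl)-4H-chromen-4-one
Product: 21 6-[5,7-dihydroxy-2-(4-methoxyphenyl)-4-oxo-4H-chromen-8-yl]-5,7-dihydroxy-2-(4-methoxyphenyl)-4H-chromen-4-one
Conditions: H2 (1 atm), Pd/C (10% palladium on carbon), THF–MeOH, rt
Reagents that add atoms: none
Why: Hydrogenolysis of four aryl benzyl ethers; the aryl methyl ethers are inert and chromone C2=C3 bonds are not reduced under these mild conditions.

## Compound list

1 | methyl 2,4,6-trihydroxybenzoate | COC(=O)c1c(O)cc(O)cc1O | starting material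
2 | methyl 2,6-dihydroxy-4-(methoxymethoxy)benzoate | COCOc1cc(O)c(C(=O)OC)c(O)c1 | intermediate
3 | methyl 2,6-bis(benzyloxy)-4-(methoxymethoxy)benzoate | COCOc1cc(OCc2ccccc2)c(C(=O)OC)c(OCc2ccccc2)c1 | intermediate
4 | lithium 2-[2,6-bis(benzyloxy)-4-(methoxymethoxy)phenyl]ethynolate | [Li+].[O-]C#Cc1c(OCc2ccccc2)cc(OCOC)cc1OCc1ccccc1 | intermediate (not isolated)
5 | {[2,6-bis(benzyloxy)-4-(methoxymethoxy)phenyl]ethynyloxy}tri(propan-2-yl)silane | CC(C)[Si](OC#Cc1c(OCc2ccccc2)cc(OCOC)cc1OCc1ccccc1)(C(C)C)C(C)C | intermediate
6 | 3-ethoxycyclobut-2-en-1-one | CCOC1=CC(=O)C1 | starting material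
7 | 3-(benzyloxy)cyclobut-2-en-1-one | O=C1C=C(OCc2ccccc2)C1 | intermediate
8 | 3-(benzyloxy)buta-1,3-dien-1-one | O=C=CC(=C)OCc1ccccc1 | intermediate (not isolated)
9 | 2-[2,6-bis(benzyloxy)-4-(methoxymethoxy)phenyl]-4-[1-(benzyloxy)ethenyl]-3-(triisopropylsilyloxy)cyclobut-2-en-1-one (racemic) | O=C1C(c2c(OCc3ccccc3)cc(OCOC)cc2OCc2ccccc2)=C(O[Si](C(C)C)(C(C)C)C(C)C)C1C(=C)OCc1ccccc1 | intermediate (not isolated)
10 | (3E)-2-[2,6-bis(benzyloxy)-4-(methoxymethoxy)phenyl]-5-(benzyloxy)-3-(triisopropylsilyloxy)hexa-1,3,5-trien-1-one | O=C=C(c1c(OCc2ccccc2)cc(OCOC)cc1OCc1ccccc1)/C(O[Si](C(C)C)(C(C)C)C(C)C)=C\C(=C)OCc1ccccc1 | intermediate (not isolated)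
11 | 2-[2,6-bis(benzyloxy)-4-(methoxymethoxy)phenyl]-5-(benzyloxy)-3-(triisopropylsilyloxy)cyclohexa-2,4-dien-1-one | O=C1CC(OCc2ccccc2)=CC(O[Si](C(C)C)(C(C)C)C(C)C)=C1c1c(OCc2ccccc2)cc(OCOC)cc1OCc1ccccc1 | intermediate (not isolated)
12 | 2',4,6'-tris(benzyloxy)-4'-(methoxymethoxy)-6-(triisopropylsilyloxy)-[1,1'-biphenyl]-2-ol | Oc1cc(OCc2ccccc2)cc(O[Si](C(C)C)(C(C)C)C(C)C)c1-c1c(OCc2ccccc2)cc(OCOC)cc1OCc1ccccc1 | intermediate
13 | triisopropyl{[2',4,6,6'-tetrakis(benzyloxy)-4'-(methoxymethoxy)-[1,1'-biphenyl]-2-yl]oxy}silane | CC(C)[Si](Oc1cc(OCc2ccccc2)cc(OCc2ccccc2)c1-c1c(OCc2ccccc2)cc(OCOC)cc1OCc1ccccc1)(C(C)C)C(C)C | intermediate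
14 | 2',4,6,6'-tetrakis(benzyloxy)-4'-(methoxymethoxy)-[1,1'-biphenyl]-2-ol | Oc1cc(OCc2ccccc2)cc(OCc2ccccc2)c1-c1c(OCc2ccccc2)cc(OCOC)cc1OCc1ccccc1 | intermediate (not isolated)
15 | 2',4,6,6'-tetrakis(benzyloxy)-[1,1'-biphenyl]-2,4'-diol | Oc1cc(OCc2ccccc2)cc(OCc2ccccc2)c1-c1c(OCc2ccccc2)cc(O)cc1OCc1ccccc1 | intermediate
16 | 2',4,6,6'-tetrakis(benzyloxy)-2,4'-dihydroxy-[1,1'-biphenyl]-3,3'-dicarbaldehyde (racemic axis) | O=Cc1c(O)c(-c2c(OCc3ccccc3)cc(O)c(C=O)c2OCc2ccccc2)c(OCc2ccccc2)cc1OCc1ccccc1 | intermediate
17 | 1-ethynyl-4-methoxybenzene | COc1ccc(C#C)cc1 | starting material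
18 | 1,1'-[2',4,6,6'-tetrakis(benzyloxy)-2,4'-dihydroxy-[1,1'-biphenyl]-3,3'-diyl]bis[3-(4-methoxyphenyl)prop-2-yn-1-ol] (mixture of diastereomers) | OC(C#Cc1ccc(OC)cc1)c1c(O)c(-c2c(OCc3ccccc3)cc(O)c(C(O)C#Cc3ccc(OC)cc3)c2OCc2ccccc2)c(OCc2ccccc2)cc1OCc1ccccc1 | intermediate
19 | 1,1'-[2',4,6,6'-tetrakis(benzyloxy)-2,4'-dihydroxy-[1,1'-biphenyl]-3,3'-diyl]bis[3-(4-methoxyphenyl)prop-2-yn-1-one] (racemic axis) | O=C(C#Cc1ccc(OC)cc1)c1c(O)c(-c2c(OCc3ccccc3)cc(O)c(C(=O)C#Cc3ccc(OC)cc3)c2OCc2ccccc2)c(OCc2ccccc2)cc1OCc1ccccc1 | intermediate
20 | 5,7-bis(benzyloxy)-6-[5,7-bis(benzyloxy)-2-(4-methoxyphenyl)-4-oxo-4H-chromen-8-yl]-2-(4-methoxyphenyl)-4H-chromen-4-one | COc1ccc(-c2cc(=O)c3c(OCc4ccccc4)c(-c4c(OCc5ccccc5)cc(OCc5ccccc5)c5c(=O)cc(-c6ccc(OC)cc6)oc45)c(OCc4ccccc4)cc3o2)cc1 | intermediate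
21 | 6-[5,7-dihydroxy-2-(4-methoxyphenyl)-4-oxo-4H-chromen-8-yl]-5,7-dihydroxy-2-(4-methoxyphenyl)-4H-chromen-4-one | COc1ccc(-c2cc(=O)c3c(O)c(-c4c(O)cc(O)c5c(=O)cc(-c6ccc(OC)cc6)oc45)c(O)cc3o2)cc1 | target

## Step count and risks

Total step count: 12.
Longest linear sequence: 11 steps (steps 1, 2, 3, 5, 6, 7, 8, 9, 10, 11, 12); step 4 is a one-step side branch.

Steps least certain to work:

**Step 5 (key step).** The [2+2] union of 8 with 5 may be too slow, because the reacting alkyne carbon carries a di-ortho-substituted aryl. Ketene dimerisation, thermal decay of the ynol ether and acylation of 12 by surplus ketene would then consume the partners. The fallback sets out from 3 and returns at 15, and makes the biaryl bond by cross-coupling.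
- 3 would be saponified (KOH, aqueous DMSO, 100 °C) to 2,6-bis(benzyloxy)-4-(methoxymethoxy)benzoic acid F1.
- One portion would undergo decarboxylative iodination (I2, K3PO4, MeCN, 100 °C) to 1,3-bis(benzyloxy)-2-iodo-5-(methoxymethoxy)benzene F2.
- A second portion would undergo protodecarboxylation (Ag2CO3 cat., AcOH cat., DMSO, 120 °C) to 1,3-bis(benzyloxy)-5-(methoxymethoxy)benzene F3.
- Lithiation of F3 next to the methoxymethoxy group (n-BuLi, THF, 0 °C) and quenching with 2-isopropoxy-4,4,5,5-tetramethyl-1,3,2-dioxaborolane would give 2-[2,4-bis(benzyloxy)-6-(methoxymethoxy)phenyl]-4,4,5,5-tetramethyl-1,3,2-dioxaborolane F4.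
- Suzuki–Miyaura coupling of F2 with F4 (Pd(OAc)2, SPhos, K3PO4, toluene–water, 100 °C) would give 2',4,6,6'-tetrakis(benzyloxy)-2,4'-bis(methoxymethoxy)-1,1'-biphenyl F5.
- HCl in methanol would remove both acetals to give 15.

The iodide marks the carbon between the two benzyloxy groups (ring A of unit 1) and the boronate the carbon next to the acetal oxygen (ring A of unit 2), so the oxygen pattern of 15 is reproduced.

**Step 3.** Addition of LiCHBr2 to an ester flanked by two benzyloxy groups may be incomplete. Once butyllithium is present, ring lithiation next to the methoxymethoxy group or benzylic deprotonation may follow, and then silylation on carbon. The fallback sets out from 3 and returns at 5, and needs no alkyllithium.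
- Reduction (LiAlH4, THF, 0 °C) would give [2,6-bis(benzyloxy)-4-(methoxymethoxy)phenyl]methanol F6.
- Oxidation (MnO2, CH2Cl2) would give 2,6-bis(benzyloxy)-4-(methoxymethoxy)benzaldehyde F7.
- Ohira–Bestmann alkynylation (dimethyl (1-diazo-2-oxopropyl)phosphonate, K2CO3, MeOH) would give 1,3-bis(benzyloxy)-2-ethynyl-5-(methoxymethoxy)benzene F8.
- Deprotonation with LiN(SiMe3)2, oxidation of the lithium acetylide with t-BuOOLi to ynolate 4 and O-silylation with TIPSOTf would give 5.

**Step 4.** Benzyl alcohol may attack the ring carbonyl and cleave the ring to acetoacetate-type esters, or the ring may open thermally during a slow exchange. The fallback sets out from 6 and returns at 7. Hydrolysis with cold dilute HCl would give cyclobutane-1,3-dione F9, handled as its enol 3-hydroxycyclobut-2-en-1-one. Mitsunobu O-benzylation (BnOH, PPh3, DIAD, THF, 0 °C) would then give 7.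

**Step 9.** The double addition may be incomplete, because each aldehyde lies between two ortho oxygens and is deactivated as its ortho-phenoxide. The carbinols of 18 may also ionise to ortho-quinone methides on work-up. The fallback sets out from 16 and returns at 20, and uses the acetophenone–chalcone route.
- The smaller and more reactive MeMgBr (THF, 0 °C) would give 1,1'-[2',4,6,6'-tetrakis(benzyloxy)-2,4'-dihydroxy-[1,1'-biphenyl]-3,3'-diyl]di(ethan-1-ol) F10.
- MnO2 would give 1,1'-[2',4,6,6'-tetrakis(benzyloxy)-2,4'-dihydroxy-[1,1'-biphenyl]-3,3'-diyl]di(ethan-1-one) F11.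
- Claisen–Schmidt condensation with 4-methoxybenzaldehyde (KOH, EtOH–THF) would give (2E,2'E)-1,1'-[2',4,6,6'-tetrakis(benzyloxy)-2,4'-dihydroxy-[1,1'-biphenyl]-3,3'-diyl]bis[3-(4-methoxyphenyl)prop-2-en-1-one] F12.
- Oxidative cyclisation (I2 cat., DMSO, 120 °C) would give 20.

**Step 11.** The phenoxide may close 5-exo-dig onto the α-carbon and give aurones. The fallback sets out from 19 and returns at 20. Conjugate addition of Et2NH (EtOH–THF, 25 °C) would give 1,1'-[2',4,6,6'-tetrakis(benzyloxy)-2,4'-dihydroxy-[1,1'-biphenyl]-3,3'-diyl]bis[3-(diethylamino)-3-(4-methoxyphenyl)prop-2-en-1-one] F13. Warming with AcOH would then cyclise it by addition–elimination. The nitrogen-bearing carbon is the only electrophilic position, so only the six-membered ring can form.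

## Further compounds

F1 | step 5 | 2,6-bis(benzyloxy)-4-(methoxymethoxy)benzoic acid | COCOc1cc(OCc2ccccc2)c(C(=O)O)c(OCc2ccccc2)c1
F2 | step 5 | 1,3-bis(benzyloxy)-2-iodo-5-(methoxymethoxy)benzene | COCOc1cc(OCc2ccccc2)c(I)c(OCc2ccccc2)c1
F3 | step 5 | 1,3-bis(benzyloxy)-5-(methoxymethoxy)benzene | COCOc1cc(OCc2ccccc2)cc(OCc2ccccc2)c1
F4 | step 5 | 2-[2,4-bis(benzyloxy)-6-(methoxymethoxy)phenyl]-4,4,5,5-tetramethyl-1,3,2-dioxaborolane | COCOc1cc(OCc2ccccc2)cc(OCc2ccccc2)c1B1OC(C)(C)C(C)(C)O1
F5 | step 5 | 2',4,6,6'-tetrakis(benzyloxy)-2,4'-bis(methoxymethoxy)-1,1'-biphenyl | COCOc1cc(OCc2ccccc2)cc(OCc2ccccc2)c1-c1c(OCc2ccccc2)cc(OCOC)cc1OCc1ccccc1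
F6 | step 3 | [2,6-bis(benzyloxy)-4-(methoxymethoxy)phenyl]methanol | COCOc1cc(OCc2ccccc2)c(CO)c(OCc2ccccc2)c1
F7 | step 3 | 2,6-bis(benzyloxy)-4-(methoxymethoxy)benzaldehyde | COCOc1cc(OCc2ccccc2)c(C=O)c(OCc2ccccc2)c1
F8 | step 3 | 1,3-bis(benzyloxy)-2-ethynyl-5-(methoxymethoxy)benzene | COCOc1cc(OCc2ccccc2)c(C#C)c(OCc2ccccc2)c1
F9 | step 4 | cyclobutane-1,3-dione (enol form, 3-hydroxycyclobut-2-en-1-one) | O=C1C=C(O)C1
F10 | step 9 | 1,1'-[2',4,6,6'-tetrakis(benzyloxy)-2,4'-dihydroxy-[1,1'-biphenyl]-3,3'-diyl]di(ethan-1-ol) | CC(O)c1c(O)c(-c2c(OCc3ccccc3)cc(O)c(C(C)O)c2OCc2ccccc2)c(OCc2ccccc2)cc1OCc1ccccc1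
F11 | step 9 | 1,1'-[2',4,6,6'-tetrakis(benzyloxy)-2,4'-dihydroxy-[1,1'-biphenyl]-3,3'-diyl]di(ethan-1-one) | CC(=O)c1c(O)c(-c2c(OCc3ccccc3)cc(O)c(C(C)=O)c2OCc2ccccc2)c(OCc2ccccc2)cc1OCc1ccccc1
F12 | step 9 | (2E,2'E)-1,1'-[2',4,6,6'-tetrakis(benzyloxy)-2,4'-dihydroxy-[1,1'-biphenyl]-3,3'-diyl]bis[3-(4-methoxyphenyl)prop-2-en-1-one] | O=C(/C=C/c1ccc(OC)cc1)c1c(O)c(-c2c(OCc3ccccc3)cc(O)c(C(=O)/C=C/c3ccc(OC)cc3)c2OCc2ccccc2)c(OCc2ccccc2)cc1OCc1ccccc1
F13 | step 11 | 1,1'-[2',4,6,6'-tetrakis(benzyloxy)-2,4'-dihydroxy-[1,1'-biphenyl]-3,3'-diyl]bis[3-(diethylamino)-3-(4-methoxyphenyl)prop-2-en-1-one] | O=C(C=C(N(CC)CC)c1ccc(OC)cc1)c1c(O)c(-c2c(OCc3ccccc3)cc(O)c(C(=O)C=C(N(CC)CC)c3ccc(OC)cc3)c2OCc2ccccc2)c(OCc2ccccc2)cc1OCc1ccccc1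
A1 | alternative 1 | 5,7-bis(benzyloxy)-6-[5,7-bis(benzyloxy)-2-(4-methoxyphenyl)-4-oxo-4H-chromen-8-yl]-2-(4-methoxyphenyl)-4H-chromen-4-one | COc1ccc(-c2cc(=O)c3c(OCc4ccccc4)c(-c4c(OCc5ccccc5)cc(OCc5ccccc5)c5c(=O)cc(-c6ccc(OC)cc6)oc45)c(OCc4ccccc4)cc3o2)cc1
A2 | alternative 1 | 2',4,6,6'-tetrakis(benzyloxy)-3,3'-bis[(triphenyl-λ5-phosphanylidene)acetyl]-[1,1'-biphenyl]-2,4'-diyl bis(4-methoxybenzoate) | COc1ccc(C(=O)Oc2c(-c3c(OCc4ccccc4)c(C(=O)C=P(c4ccccc4)(c4ccccc4)c4ccccc4)c(OC(=O)c4ccc(OC)cc4)cc3OCc3ccccc3)c(OCc3ccccc3)cc(OCc3ccccc3)c2C(=O)C=P(c2ccccc2)(c2ccccc2)c2ccccc2)cc1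
A3 | alternative 2 | 5,7-bis(benzyloxy)-2-(4-methoxyphenyl)-8-(2,4,6-trihydroxyphenyl)-4H-chromen-4-one | Oc1cc(O)c(-c2c(OCc3ccccc3)cc(OCc3ccccc3)c3c(=O)cc(-c4ccc(OC)cc4)oc23)c(O)c1
A4 | alternative 2 | methyl 6-[5,7-bis(benzyloxy)-2-(4-methoxyphenyl)-4-oxo-4H-chromen-8-yl]-3,5-dioxohexanoate | COC(=O)CC(=O)CC(=O)Cc1c(OCc2ccccc2)cc(OCc2ccccc2)c2c(=O)cc(-c3ccc(OC)cc3)oc12
A5 | alternative 3 | 5,7-dihydroxy-2-(4-methoxyphenyl)-8-[2,4,6-tris(benzyloxy)phenyl]-4H-chromen-4-one | COc1ccc(-c2cc(=O)c3c(O)cc(O)c(-c4c(OCc5ccccc5)cc(OCc5ccccc5)cc4OCc4ccccc4)c3o2)cc1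
A6 | alternative 3 | 1-methoxy-4-[2,4,6-tris(benzyloxy)phenyl]-1,3-bis(trimethylsilyloxy)buta-1,3-diene | COC(O[Si](C)(C)C)=CC(O[Si](C)(C)C)=Cc1c(OCc2ccccc2)cc(OCc2ccccc2)cc1OCc1ccccc1
A7 | alternative 3 | 5-bromo-2-(4-methoxyphenyl)-4H-pyran-4-one | COc1ccc(-c2cc(=O)c(Br)co2)cc1
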